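## Retrosynthetic overview

1. Xenibecin comes from its C11 ketone by a late methylenation. The bis-acetal, the diene and the carbinol are already in place at that point.
2. The (E)-cyclononenone comes from Grob fragmentation of a cis-hydrindane γ-hydroxy mesylate, which breaks C7–C11 and makes C7=C8 and C11=O.
3. The pyran comes from a methoxy-transfer cyclisation of a C1 dimethyl acetal onto a C3 dienal. The dienal side chain is grown from the carvone isopropenyl group by ene chlorination, allyl–alkenyl Suzuki coupling and a Schenck ene reaction.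
4. The hydrindane cyclopentane comes from a photocatalytic HAT cycloisomerisation of an alkenyl 1,4-diol, which forms C7–C8 and the quaternary C7 (new reaction).
5. The diol comes from (S)-carvone, HC(OMe)3 and a C3 Grignard reagent. Ring order: cyclohexene (bought), then cyclopentane, then pyran, then the nine-membered ring (the six- and five-membered rings merge on fragmentation).

**Numbering.** Xenicane numbering is used throughout. Carvone C1 becomes C11, C2 becomes C7 (its methyl is C18), C3 becomes C6, C4 becomes C5, C5 becomes C4a and C6 becomes C11a. The isopropenyl group supplies C4, C3 and C12.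

**Assumption.** Alkenyl boronate 8 is taken as a purchased reagent. If it is not available, it is one step from 2-methylbut-3-yn-2-ol and HBpin.

## Route

**Step 1**
Reactants: 1 (S)-(+)-carvone; 2 trimethyl orthoformate
Product: 3 (5S,6S)-6-(dimethoxymethyl)-2-methyl-5-(prop-1-en-2-yl)cyclohex-2-en-1-one (CH(OMe)2 trans to isopropenyl)
Conditions: i-Pr2NEt, TMSOTf, CH2Cl2, 0 °C; then 2, −78 → −40 °C (one pot)
Reagents that add atoms: trimethyl orthoformate, COC(OC)OC
Why: Soft enolisation gives the cross-conjugated 2-silyloxydiene, which adds to the dimethoxycarbenium ion (Mukaiyama/Noyori-type acetal aldol) anti to the isopropenyl group, and the epimerisable new C11a centre settles trans-diequatorial to the purchased C4a centre.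

**Step 2**
Reactants: 3; 4 3-chloropropan-1-ol (used as its Normant reagent)
Product: 5 (1S,5S,6R)-6-(dimethoxymethyl)-1-(3-hydroxypropyl)-2-methyl-5-(prop-1-en-2-yl)cyclohex-2-en-1-ol (chain trans to isopropenyl, pseudo-axial)
Conditions: 4, i-PrMgCl then Mg, THF; LaCl3·2LiCl, 3, THF, −20 → 0 °C
Reagents that add atoms: 3-(chloromagnesiooxy)propylmagnesium chloride, Cl[Mg]CCCO[Mg]Cl
Why: Lanthanide-assisted Grignard 1,2-addition outruns enolisation/β-elimination and conjugate addition, with axial attack anti to the isopropenyl group, and the new C11 centre is only a relay that is erased in step 9.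

**Step 3 (key step)**
Reactants: 5
Product: 6 (1S,3aS,4R,5S,7aR)-4-(dimethoxymethyl)-7a-methyl-5-(prop-1-en-2-yl)octahydro-3aH-indene-1,3a-diol (cis-hydrindane; C8-OH, C11-OH and C7-Me all on one face)
Conditions: [Ir(dF(CF3)ppy)2(dtbbpy)]PF6 (1 mol %), quinuclidine (10 mol %), Bu4N·H2PO4 (25 mol %), 2,4,6-(i-Pr)3C6H2SH (5 mol %), MeCN, 450 nm LEDs, 25 °C, Ar
Reagents that add atoms: none (isomerisation)
Why: Proposed new method: a redox-neutral cycloisomerisation of an alkenol through its α-hydroxy C–H bond, in which Ir(III)* oxidises quinuclidine, the quinuclidinium radical cation abstracts the hydridic, phosphate-H-bond-activated C8–H, the nucleophilic α-hydroxyalkyl radical closes 5-exo-trig from the pseudo-axial tether onto C7 of the unactivated trisubstituted alkene (giving the cis-fused ring and quaternary C7), the C6 radical is capped by ArSH, and ArS• is returned by Ir(II)/quinuclidinium; the C8–O bond sits anti to the alkene and dihydrogen phosphate bridges the C8 and C11 hydroxyls, so C8-OH ends syn to C11-OH and C7-Me; the closest known reactions are the H-bond-assisted photoredox/HAT α-alkylation of alcohols with acrylates (intermolecular Giese only), ketyl–olefin 5-exo cyclisations, and Ueno–Stork closures onto 2-methylcyclohexenyl systems.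

**Step 4**
Reactants: 6
Product: 7, the 5-(3-chloroprop-1-en-2-yl) analogue of 6 (CH2Cl = C12, =CH2 = C3)
Conditions: Ca(OCl)2, CO2(s), CH2Cl2/H2O, 0 °C
Reagents that add atoms: calcium hypochlorite (HOCl source), [Ca+2].[O-]Cl.[O-]Cl
Why: Ene-type allylic chlorination with HOCl hits the only alkene present, shifts the double bond, tolerates free alcohols and the acetal, and touches no stereocentre.

**Step 5**
Reactants: 7; 8 (E)-2-methyl-4-(4,4,5,5-tetramethyl-1,3,2-dioxaborolan-2-yl)but-3-en-2-ol
Product: 9, the skipped-diene triol with C4(=C3H2)–C12H2–(E)-C13H=C14H–C15Me2OH on the hydrindane diol core of 6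
Conditions: Pd(PPh3)4 (5 mol %), K3PO4 (aq), THF, 50 °C
Reagents that add atoms: 8, CC(C)(O)/C=C/B1OC(C)(C)C(C)(C)O1
Why: Suzuki–Miyaura allyl–alkenyl coupling runs through a 2-substituted π-allyl-Pd whose two CH2 termini are equivalent, so there is no regiochemical issue, and the (E)-boronate geometry is retained at C13=C14.

**Step 6**
Reactants: 9
Product: 10, the C8 methanesulfonate of 9 (C11-OH and C15-OH free)
Conditions: MsCl (1.2 equiv), Et3N, CH2Cl2, −30 °C
Reagents that add atoms: methanesulfonyl chloride, CS(=O)(=O)Cl
Why: Sulfene mesylation selects the single secondary alcohol over the two tertiary ones and installs the nucleofuge with retention at C8 (syn to C7-Me).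

**Step 7**
Reactants: 10
Product: 11, the (4E,13E)-dienal OHC(C3)–C4(=C12H–C13H=C14H–C15Me2OH)–C4a, with C13 trans to CHO and the mesylate and C1 acetal unchanged
Conditions: O2, methylene blue, MeCN, white LEDs, 0 °C; then Ac2O (1.2 equiv), pyridine, DMAP, 0 °C → rt
Reagents that add atoms: dioxygen, O=O
Why: In the Schenck ene reaction 1O2 can bond only to terminal C3 of the 1,1-disubstituted alkene and removes the doubly allylic C12–H geminal to the bulky ring (C13=C14 is carbinol-deactivated and neopentyl-hindered), Kornblum–DeLaMare-type dehydration of the primary peracetate gives the dienal, and DMAP equilibrates it by reversible conjugate addition to the more stable (E)-enal.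

**Step 8**
Reactants: 11
Product: 12, the tricyclic bis-acetal mesylate: a 1,3-dimethoxy pyran trans-fused to the hydrindane, (1S,3S), with C3-OMe axial and C1-OMe equatorial, and the 4(12)E,13E-diene
Conditions: PPTS (10 mol %), MeOH, rt
Reagents that add atoms: methanol, CO (supplies the C3-OMe; one MeOH is released from C1, so the step is a net isomerisation)
Why: In this acid-catalysed transacetalisation the C3 methyl hemiacetal captures the C1 oxocarbenium ion, and the reversible process converges, under control of C4a/C11a, on axial C3-OMe (anomeric effect, no A1,3 clash with the alkylidene) and equatorial C1-OMe (avoids syn-diaxial OMe/OMe); minor anomers can be resubmitted.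

**Step 9**
Reactants: 12
Product: 13, the (7E)-cyclononenone (xenibecin with C11=O in place of C11=CH2)
Conditions: KOt-Bu (1.1 equiv), THF/t-BuOH, −20 → 0 °C
Reagents that add atoms: none
Why: In this Grob fragmentation C8–OMs is antiperiplanar to C7–C11 and syn to C7-Me, so concerted cleavage gives the ketone and only the (E)-C7=C8 alkene, and near-stoichiometric base leaves nothing to cause β-elimination or C11a epimerisation.

**Step 10**
Reactants: 13
Product: 14 xenibecin, (1S,3S,4E,4aS,7E,11aR)
Conditions: Cp2TiMe2 (3 equiv), toluene/THF, 70 °C, dark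
Reagents that add atoms: dimethyltitanocene, [CH3-].[CH3-].[Ti+4].c1cc[cH-]c1.c1cc[cH-]c1
Why: Petasis methylenation is neither basic nor Lewis acidic, so the enolisable β-alkoxy ketone becomes the exocyclic methylene without E1cB loss of acetal oxygen or epimerisation, and the tertiary alcohol only consumes one equivalent of reagent.

## Compound list

| No. | Name | SMILES | Role |
|---|---|---|---|
| 1 | (S)-(+)-carvone | C=C(C)[C@H]1CC=C(C)C(=O)C1 | starting material |
| 2 | trimethyl orthoformate | COC(OC)OC | starting material |
| 3 | (5S,6S)-6-(dimethoxymethyl)carvone | C=C(C)[C@H]1CC=C(C)C(=O)[C@@H]1C(OC)OC | intermediate |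
| 4 | 3-chloropropan-1-ol | OCCCCl | starting material |
| 5 | (1S,5S,6R)-alkenyl 1,4-diol | C=C(C)[C@H]1CC=C(C)[C@](O)(CCCO)[C@@H]1C(OC)OC | intermediate |
| 6 | (1S,3aS,4R,5S,7aR)-cis-hydrindane-1,3a-diol | C=C(C)[C@H]1CC[C@]2(C)[C@@H](O)CC[C@]2(O)[C@@H]1C(OC)OC | intermediate |
| 7 | allylic chloride | C=C(CCl)[C@H]1CC[C@]2(C)[C@@H](O)CC[C@]2(O)[C@@H]1C(OC)OC | intermediate |
| 8 | (E)-3-hydroxy-3-methylbut-1-enyl-Bpin | CC(C)(O)/C=C/B1OC(C)(C)C(C)(C)O1 | starting material |
| 9 | skipped-diene triol | C=C(C/C=C/C(C)(C)O)[C@H]1CC[C@]2(C)[C@@H](O)CC[C@]2(O)[C@@H]1C(OC)OC | intermediate |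
| 10 | C8 mesylate | C=C(C/C=C/C(C)(C)O)[C@H]1CC[C@]2(C)[C@@H](OS(C)(=O)=O)CC[C@]2(O)[C@@H]1C(OC)OC | intermediate |
| 11 | (E,E)-dienal | O=C/C(=C/C=C/C(C)(C)O)[C@H]1CC[C@]2(C)[C@@H](OS(C)(=O)=O)CC[C@]2(O)[C@@H]1C(OC)OC | intermediate |
| 12 | tricyclic bis-acetal mesylate | C[C@]12CC[C@@H]3/C(=C\C=C\C(C)(C)O)[C@@H](OC)O[C@H](OC)[C@H]3[C@@]1(O)CC[C@@H]2OS(C)(=O)=O | intermediate |
| 13 | (E)-cyclononenone | O=C1CC/C=C(\C)CC[C@@H]2/C(=C\C=C\C(C)(C)O)[C@@H](OC)O[C@H](OC)[C@@H]12 | intermediate |
| 14 | xenibecin | C=C1CC/C=C(\C)CC[C@@H]2/C(=C\C=C\C(C)(C)O)[C@@H](OC)O[C@H](OC)[C@@H]12 | target |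

## Summary

Total step count: 10. Longest linear sequence: 10 steps, from (S)-carvone.

**Steps most likely to fail**

1. **Step 3 (new photocatalytic cycloisomerisation).**
   - Risks: slow 5-exo closure onto the methyl-bearing alkene carbon, off-site HAT, and modest C8 selectivity.
   - Fallback (known chemistry, +1 step): oxidise the primary alcohol of 5 to the γ-hydroxy aldehyde/lactol (SO3·py, DMSO). Then close C7–C8 reductively with SmI2/HMPA/t-BuOH (ketyl–olefin cyclisation), where the hydroxyl-chelated Sm ketyl gives the same syn-1,3-diol 6.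
2. **Step 7 (Schenck ene and dehydration).**
   - Risks: a sluggish 1,1-disubstituted alkene, a competing ene reaction at C13=C14, and incomplete E/Z equilibration at C4=C12.
   - Fallback (polar route, +1 step): run a second HOCl ene-chlorination of 10, placing Cl at C3 with loss of the doubly allylic C12–H. Then oxidise the resulting dienyl chloride to dienal 11 with an N-oxide (NMO) or under Kornblum conditions.
3. **Step 2 (1,2-addition to the hindered, enolisable β-keto acetal).**
   - Risks: enolisation with loss of MeOH, or reduction of the ketone.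
   - Fallback (+1 step): add allylmagnesium bromide, which reacts fast with hindered ketones. Then carry out chemoselective hydroboration–oxidation of the monosubstituted alkene (Sia2BH; NaBO3) to reach the same diol 5.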